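**Retrosynthetic overview**
- Target ⇒ twofold amide coupling of 1H-pyrrole-2-carboxylic acid onto a cyclobutane carrying two CH2NH2 groups and two 2-aminoimidazoles. The CH2NH2 groups come from nitriles, the 2-aminoimidazoles from bromomethyl ketones and N-Boc-guanidine.
- All-trans 3,4-diacetylcyclobutane-1,2-dicarbonitrile ⇒ ring contraction (nitrogen deletion through a 1,1-diazene) of a 2,5-diacetylpyrrolidine-3,4-dicarbonitrile; the pyrrolidine C2–C5 bond becomes the fourth cyclobutane bond.
- Stereo logic: the two cyano-bearing carbons (trans from fumaronitrile, absolute sense from the catalyst) are not enolisable under any condition used and carry the chirality. The two acetyl-bearing carbons are set afterwards by acid equilibration to the all-trans isomer.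
- Pyrrolidine ⇒ catalytic asymmetric three-component [3+2] cycloaddition of aminoacetone, methylglyoxal and fumaronitrile.
- Ring order: pyrrolidine, then cyclobutane (by contraction), then the two imidazoles; the pyrroles are bought.

Assumption: the ligand enantiomer in step 1 is taken to be the one that gives the (3R,4R) pyrrolidine; one calibration run settles the choice.

**Step 1**
Reactants: 1 aminoacetone hydrochloride; 2 methylglyoxal (anhydrous THF solution); 3 fumaronitrile
Product: 5 (2R,3R,4R,5S)-2,5-diacetylpyrrolidine-3,4-dicarbonitrile, via imine 4 (not isolated)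
Conditions: Cu(CH3CN)4PF6 (5 mol %), DTBM-SEGPHOS (5.5 mol %, whichever enantiomer leads to 5), Et3N (1.0 equiv, slow addition), 4 Å MS, THF, −20 °C
Reagents that add atoms: none
Why: Proposed new method: a symmetric 1,3-diacetyl azomethine ylide has not been used in catalytic asymmetric cycloaddition; slowly liberated aminoacetone condenses at the aldehyde carbon of methylglyoxal to give imine 4, whose CH2 (between C=N and C=O) is deprotonated on monovalent copper as a five-membered N,O-chelate just like a glycinate imine, and the W-shaped metallo-ylide adds to fumaronitrile by a stepwise Michael–Mannich sequence in the bisphosphine pocket; the alkene geometry fixes C3/C4 trans, the W-ylide gives C2/C5 cis, and since dipole and dipolarophile are both symmetric there is no endo/exo question, so ligand-controlled facial selection on fumaronitrile is the only variable and sets (3R,4R) (C2/C5 are re-set in step 2); closest known reaction type: Cu- or Ag-catalysed asymmetric [3+2] cycloaddition of α-iminoester azomethine ylides with fumaronitrile or fumarates, including three-component versions from glyoxylates.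

**Step 2**
Reactants: 5 (2R,3R,4R,5S)-2,5-diacetylpyrrolidine-3,4-dicarbonitrile
Product: 8 (1R,2R,3S,4S)-3,4-diacetylcyclobutane-1,2-dicarbonitrile, via isodiazene 6 (not isolated), via cis-diacetyl cyclobutane 7 (not isolated)
Conditions: PhI(OH)OTs (2.5 equiv), H2NCO2NH4 (8 equiv), CF3CH2OH, 80 °C; aqueous wash; then TsOH·H2O (20 mol %), ClCH2CH2Cl, 60 °C
Reagents that add atoms: none
Why: Iodonitrene-mediated nitrogen deletion (1,1-diazene ring contraction of a pyrrolidine): electrophilic N-transfer to the ring NH gives isodiazene 6, stepwise homolytic loss of N2 leaves an acyl-stabilised 1,4-diradical that closes the C2–C5 bond to cyclobutane 7 without touching the cyano-bearing carbons, and acid-catalysed enolisation then inverts the acetyl carbon that is cis to both neighbours, funnelling to the all-trans thermodynamic isomer 8 while the non-enolisable cyano-bearing carbons keep the absolute configuration.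

**Step 3**
Reactants: 8 (1R,2R,3S,4S)-3,4-diacetylcyclobutane-1,2-dicarbonitrile
Product: 9 (1R,2R,3S,4S)-3,4-bis(2-bromoacetyl)cyclobutane-1,2-dicarbonitrile
Conditions: Br2 (2.1 equiv), MeOH, 0 °C → rt; H2O
Reagents that add atoms: bromine, BrBr
Why: Regioselective acid-catalysed α-bromination of methyl ketones in methanol goes to the CH3 side (less substituted enol; the exocyclic cyclobutylidene enol is disfavoured), and the ring carbons are already at the thermodynamic all-trans arrangement.

**Step 4**
Reactants: 9 (1R,2R,3S,4S)-3,4-bis(2-bromoacetyl)cyclobutane-1,2-dicarbonitrile; 10 N-Boc-guanidine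
Product: 12 (1S,2S,3R,4R)-3,4-bis(2-amino-1H-imidazol-5-yl)cyclobutane-1,2-dicarbonitrile, via bis-Boc aminoimidazole 11 (not isolated)
Conditions: 10 (6 equiv), DMF, rt; concentrate; TFA/CH2Cl2 (1:1), rt; basic ion-exchange resin
Reagents that add atoms: none
Why: Guanidine–α-haloketone cyclocondensation (N-alkylation then cyclodehydration) gives the Boc-protected 2-aminoimidazoles, and Boc acidolysis frees them (either Boc regioisomer converges); the descriptors change only because CIP priorities change, no centre is touched.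

**Step 5**
Reactants: 12 (1S,2S,3R,4R)-3,4-bis(2-amino-1H-imidazol-5-yl)cyclobutane-1,2-dicarbonitrile
Product: 13 [(1R,2R,3S,4S)-3,4-bis(2-amino-1H-imidazol-5-yl)cyclobutane-1,2-diyl]dimethanamine
Conditions: H2 (4 atm), Raney Ni, 7 M NH3 in MeOH, rt
Reagents that add atoms: none
Why: Catalytic hydrogenation of nitriles to primary amines, with NH3 suppressing secondary amines; the trans relationship of the two side chains prevents cyclic amidine or pyrrolidine formation (a trans-fused bicyclo[3.2.0] ring would be required).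

**Step 6**
Reactants: 13 [(1R,2R,3S,4S)-3,4-bis(2-amino-1H-imidazol-5-yl)cyclobutane-1,2-diyl]dimethanamine; 14 1H-pyrrole-2-carboxylic acid
Product: 16 N,N'-{[(1R,2R,3S,4S)-3,4-bis(2-amino-1H-imidazol-5-yl)cyclobutane-1,2-diyl]bis(methylene)}bis(1H-pyrrole-2-carboxamide), via benzotriazolyl ester 15 (not isolated)
Conditions: 14 (2.2 equiv), EDC·HCl (2.4 equiv), HOBt (2.4 equiv), DMF, 0 °C → rt; reversed-phase HPLC
Reagents that add atoms: none
Why: Carbodiimide/HOBt amide coupling; the primary aliphatic amines are far more nucleophilic than the guanidine-like 2-aminoimidazoles, as in the usual last-step acylations of oroidin-type amines.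

**Compound list**
1 | aminoacetone hydrochloride (1-aminopropan-2-one hydrochloride) | CC(=O)CN.Cl | starting material
2 | methylglyoxal (2-oxopropanal) | CC(=O)C=O | starting material
3 | fumaronitrile ((E)-but-2-enedinitrile) | N#C/C=C/C#N | starting material
4 | (E)-1-[(2-oxopropyl)imino]propan-2-one | CC(=O)/C=N/CC(C)=O | intermediate (not isolated)
5 | (2R,3R,4R,5S)-2,5-diacetylpyrrolidine-3,4-dicarbonitrile (2,5-cis, 3,4-trans) | CC(=O)[C@H]1[C@H](C#N)[C@@H](C#N)[C@@H](C(C)=O)N1 | intermediate
6 | [(2R,3R,4R,5S)-2,5-diacetyl-3,4-dicyanopyrrolidin-1-ium-1-ylidene]azanide (isodiazene of 5) | CC(=O)[C@H]1[C@H](C#N)[C@@H](C#N)[C@@H](C(C)=O)[N+]1=[N-] | intermediate (not isolated)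
7 | (1R,2R,3R,4S)-3,4-diacetylcyclobutane-1,2-dicarbonitrile (acetyls cis, nitriles trans) | CC(=O)[C@H]1[C@H](C#N)[C@@H](C#N)[C@H]1C(C)=O | intermediate (not isolated)
8 | (1R,2R,3S,4S)-3,4-diacetylcyclobutane-1,2-dicarbonitrile (all-trans) | CC(=O)[C@H]1[C@H](C#N)[C@@H](C#N)[C@@H]1C(C)=O | intermediate
9 | (1R,2R,3S,4S)-3,4-bis(2-bromoacetyl)cyclobutane-1,2-dicarbonitrile | BrCC(=O)[C@H]1[C@H](C#N)[C@@H](C#N)[C@@H]1C(=O)CBr | intermediate
10 | N-Boc-guanidine (tert-butyl carbamimidoylcarbamate) | CC(C)(C)OC(=O)NC(N)=N | starting material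
11 | di-tert-butyl 4,4'-[(1R,2R,3S,4S)-3,4-dicyanocyclobutane-1,2-diyl]bis(2-amino-1H-imidazole-1-carboxylate) | CC(C)(C)OC(=O)n1cc(nc1N)[C@H]1[C@H](C#N)[C@@H](C#N)[C@@H]1c1cn(C(=O)OC(C)(C)C)c(N)n1 | intermediate (not isolated)
12 | (1S,2S,3R,4R)-3,4-bis(2-amino-1H-imidazol-5-yl)cyclobutane-1,2-dicarbonitrile (all-trans) | Nc1ncc([C@H]2[C@H](C#N)[C@@H](C#N)[C@@H]2c2cnc(N)[nH]2)[nH]1 | intermediate
13 | [(1R,2R,3S,4S)-3,4-bis(2-amino-1H-imidazol-5-yl)cyclobutane-1,2-diyl]dimethanamine | Nc1ncc([C@H]2[C@H](CN)[C@@H](CN)[C@@H]2c2cnc(N)[nH]2)[nH]1 | intermediate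
14 | 1H-pyrrole-2-carboxylic acid | OC(=O)c1ccc[nH]1 | starting material
15 | 1H-benzotriazol-1-yl 1H-pyrrole-2-carboxylate | O=C(On1nnc2ccccc12)c1ccc[nH]1 | intermediate (not isolated)
16 | N,N'-{[(1R,2R,3S,4S)-3,4-bis(2-amino-1H-imidazol-5-yl)cyclobutane-1,2-diyl]bis(methylene)}bis(1H-pyrrole-2-carboxamide) | Nc1ncc([C@H]2[C@H](CNC(=O)c3ccc[nH]3)[C@@H](CNC(=O)c3ccc[nH]3)[C@@H]2c2cnc(N)[nH]2)[nH]1 | target

**Step count and risks**
Total step count: 6. Longest linear sequence: 6.

The three steps most likely to fail are steps 1, 2 and 4.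

Step 1 (the proposed new method). Risks: self-condensation of free aminoacetone, oligomerisation of methylglyoxal, low enantioselectivity with the new ylide. The fallback uses the standard ester-stabilised ylide; it sets out from 3 and comes back to the route at 7, at a cost of three extra steps.
- Glycine methyl ester hydrochloride (COC(=O)CN.Cl) and methyl glyoxylate (COC(=O)C=O) replace 1 and 2. With 3, Et3N and the same Cu(CH3CN)4PF6/DTBM-SEGPHOS catalyst (as the enantiomer that leads to the 3R,4R series here), the in-flask imine methyl 2-[(2-methoxy-2-oxoethyl)imino]acetate F1 gives dimethyl (2R,3R,4R,5S)-3,4-dicyanopyrrolidine-2,5-dicarboxylate F2.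
- Nitrogen deletion under the first-stage conditions of step 2 (α-amino esters are the proven substrate class) passes through the isodiazene [(2R,3R,4R,5S)-3,4-dicyano-2,5-bis(methoxycarbonyl)pyrrolidin-1-ium-1-ylidene]azanide F3 to dimethyl (1R,2S,3R,4R)-3,4-dicyanocyclobutane-1,2-dicarboxylate F4.
- Me(MeO)NH·HCl/iPrMgCl (THF, −20 °C) gives the bis-Weinreb amide (1R,2S,3R,4R)-3,4-dicyano-N1,N2-dimethoxy-N1,N2-dimethylcyclobutane-1,2-dicarboxamide F5.
- MeMgBr (THF, −40 → 0 °C) then gives 7, which the acid equilibration already written in step 2 takes to 8; any epimer formed at the carbonyl-bearing carbons converges there.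

Step 2. Risks: α-tosyloxylation of the methyl ketones by PhI(OH)OTs, condensation of the ketones with ammonia, and β-scission of the diradical to two alkenes. The fallback generates the same 1,1-diazene stepwise without the iodine reagent and without ammonia; it sets out from 5 and comes back at 6.
- NaNO2 in aqueous AcOH at 0 °C gives (2R,3R,4R,5S)-2,5-diacetyl-1-nitrosopyrrolidine-3,4-dicarbonitrile F6.
- TiCl3 in aqueous NH4OAc/MeOH at 0 °C reduces it to (2R,3R,4R,5S)-2,5-diacetyl-1-aminopyrrolidine-3,4-dicarbonitrile F7.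
- HgO in CH2Cl2 (0 °C → rt) oxidises F7 to isodiazene 6, which loses N2 to give 7 and then 8 as in step 2.

Step 4. Risks: the basic guanidine may open the β-cyano ketone by retro-Michael cleavage or give polyalkylation. The fallback builds the imidazoles by cyanamide condensation of an α-aminoketone under weakly acidic conditions; it sets out from 9 and comes back at 12.
- NaN(CHO)2 in MeCN at rt gives (1R,2R,3S,4S)-3,4-bis[2-(diformylamino)acetyl]cyclobutane-1,2-dicarbonitrile F8.
- HCl/MeOH at rt gives (1R,2R,3S,4S)-3,4-bis(2-aminoacetyl)cyclobutane-1,2-dicarbonitrile F9, kept as its dihydrochloride.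
- Cyanamide in water at pH 4.5 and 95 °C closes both rings to give 12.

**Further compounds**
F1 | step 1 | methyl 2-[(2-methoxy-2-oxoethyl)imino]acetate | COC(=O)C=NCC(=O)OC
F2 | step 1 | dimethyl (2R,3R,4R,5S)-3,4-dicyanopyrrolidine-2,5-dicarboxylate | COC(=O)[C@H]1[C@H](C#N)[C@@H](C#N)[C@@H](C(=O)OC)N1
F3 | step 1 | [(2R,3R,4R,5S)-3,4-dicyano-2,5-bis(methoxycarbonyl)pyrrolidin-1-ium-1-ylidene]azanide | COC(=O)[C@H]1[C@H](C#N)[C@@H](C#N)[C@@H](C(=O)OC)[N+]1=[N-]
F4 | step 1 | dimethyl (1R,2S,3R,4R)-3,4-dicyanocyclobutane-1,2-dicarboxylate | COC(=O)[C@H]1[C@H](C#N)[C@@H](C#N)[C@H]1C(=O)OC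
F5 | step 1 | (1R,2S,3R,4R)-3,4-dicyano-N1,N2-dimethoxy-N1,N2-dimethylcyclobutane-1,2-dicarboxamide | CON(C)C(=O)[C@H]1[C@H](C#N)[C@@H](C#N)[C@H]1C(=O)N(C)OC
F6 | step 2 | (2R,3R,4R,5S)-2,5-diacetyl-1-nitrosopyrrolidine-3,4-dicarbonitrile | CC(=O)[C@H]1[C@H](C#N)[C@@H](C#N)[C@@H](C(C)=O)N1N=O
F7 | step 2 | (2R,3R,4R,5S)-2,5-diacetyl-1-aminopyrrolidine-3,4-dicarbonitrile | CC(=O)[C@H]1[C@H](C#N)[C@@H](C#N)[C@@H](C(C)=O)N1N
F8 | step 4 | (1R,2R,3S,4S)-3,4-bis[2-(diformylamino)acetyl]cyclobutane-1,2-dicarbonitrile | O=CN(C=O)CC(=O)[C@H]1[C@H](C#N)[C@@H](C#N)[C@@H]1C(=O)CN(C=O)C=O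
F9 | step 4 | (1R,2R,3S,4S)-3,4-bis(2-aminoacetyl)cyclobutane-1,2-dicarbonitrile | NCC(=O)[C@H]1[C@H](C#N)[C@@H](C#N)[C@@H]1C(=O)CN
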